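Strike the clock out of these flasks first, then see what remains to reckon.

| setting | alpha | zeta | east | south |
|---|---|---|---|---|
| substrate | 0.40 M | 0.40 M | 0.40 M | 0.40 M |
| reagent | 0.13 M | 0.57 M | 0.100 M | 0.400 M |
| scavenger | 0.60 M | 0.60 M | 0.600 M | 0.600 M |
| temperature | 95 °C | 110 °C | 110 °C | 110 °C |
| remark | run made earlier | run made earlier |  |  |
| time |  |  | 25 min | 25 min |

| alpha: time / min | alpha: mono adduct / % | zeta: time / min | zeta: mono adduct / % |
|---|---|---|---|
| 3.00 | 8.9 | 4.00 | 32.6 |
| 10.0 | 17.1 | 8.00 | 28.9 |
| 15.0 | 20.4 | 12.0 | 27.3 |
| 30.0 | 22.8 | 15.0 | 26.8 |
| 40.0 | 22.7 | 20.0 | 27.1 |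
| 50.0 | 23.4 | 25.0 | 26.1 |

(standard deviation of a reading: 0.5 percentage points)

- which one finishes higher in amount of mono adduct, in percent of the substrate charged ("neither" within 2 percentage points) (east / south / neither)
- amount of mono adduct at the end, in percent of the substrate charged, east
- amount of mono adduct at the end, in percent of the substrate charged, south

*Does the time matter?* Not by my reading. Alpha stands flat from 30.0 min on, and zeta moves from 26.8% to 26.1% after 15.0 min. East is hotter than alpha, so I take both new flasks as finished at 25 min.

*What stays nearly constant, then?* Let a and m be the fractions of charged substrate left as substrate and as mono adduct, and κ the selectivity factor. Zeta's fall from 32.6% shows that mono adduct is consumed. If reagent attacks both substrate and mono adduct, it cancels when the two rates are divided, and so does time: m = (a^κ − a)/(1 − κ).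

*What is κ worth?* Alpha's last three readings average 23.0%, from 0.325 equivalents of reagent. A double product costs two reagents, so if the reagent went to these two products, I estimate double product at 4.77%, leaving a = 72.3%. Solving near κ = 1 gives a reading of κ = 1.13, the rate of attack on mono adduct over that on substrate at equal concentrations.

*But alpha ran cooler.* Yes, at 95 °C, so carrying κ to 110 °C is a risk I accept.

*Your numbers?* East has 0.250 equivalents, which gives a near 78.5% and m near 18.7%. The rule peaks at 34.5%, where a = 39.1%, which the balance places at 0.873 equivalents. South's 1.00 lies beyond that, just past the flat top.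

The forecast says south, with 18.8% for east and 33% for south, which it says “lands almost exactly at the mono maximum”. My peak stands higher than its south, though the order is the same.

The flasks give 18.8% for east and 32.8% for south, so south finishes higher.

    substrate + reagent → mono adduct + released group (k = 0.790 /M/min, Ea = 79.0 kJ/mol)
    reagent + mono adduct → double product + released group (k = 0.960 /M/min, Ea = 85.0 kJ/mol)
    reagent + double product → triple product + released group (k = 0.150 /M/min, Ea = 91.0 kJ/mol)
    reagent + triple product → tetra adduct + released group (k = 0.460 /M/min, Ea = 85.0 kJ/mol)
    substrate + released group ⇌ idle adduct, settled at all times (K = 0.770 /M, ΔH = −60.0 kJ/mol)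
    scavenger + released group → scavenged by-product (k = 11.0 /M/min, Ea = 48.0 kJ/mol)
    (constants at 110 °C)

In south, half the turnover of the substrate step was done by 1.60 min and half that of the mono adduct step by 3.33 min. At 12.5 min reagent stood at 2.93% of its charge, and by 25.0 min at 0.115%. South's answer has moved by 5 points at 0.188 M or 0.550 M of reagent. With κ, south's 35.1% of substrate gives 34.3% against 32.8%. A neighbour flask, south with 0.16 M of substrate, ends with 4.84% of substrate, for which κ gives 12.1%, and it holds 10.7% of mono adduct.

The numbers in the tables are simulated from invented constants, and the scatter is random.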